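**Plan**
- Cuts: the phenol O–allyl bond (protection); C9–O (angelate) and C10–O (acetate), each traced back to an oxirane on C8; the oxirane O–C10 bond, traced back to a chloromethyl arm; the C7–O acyl bond; and the C8–aryl bond (aryllithium plus 1,3-dichloroacetone).
- Enabling feature: C8 is a tertiary carbinol carbon on the benzene ring (ring A) whose two CH2–O arms, C9 and C10, differ only in their acyl groups, so C8 maps onto a prochiral ArC(OH)(CH2Cl)2 unit.
- Forward order: ring A is bought; C8 is attached by aryllithium addition; the C7 ester is installed; the enzyme closes the first oxirane (O–C10); acetate opens it at C10; base closes the second oxirane (O–C9); angelate opens it at C9; deallylation ends the route.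
- Stereochemistry: C8 is set by the dehalogenase, which cyclises the pro-S chloromethyl arm, and no bond to C8 is broken afterwards. The ester stereocentre comes from (R)-2-methylbutanoic acid, and the Z olefin from angelic acid used only as a carboxylate nucleophile.

Key step: step 7

Assumption: the dehalogenase variant retained after screening cyclises the pro-S chloromethyl arm of 11; a variant with the opposite preference would be accommodated by introducing angelate before acetate, with no other change.

**Step 1**
Reactants: 1 methyl 4-bromo-3-hydroxybenzoate; 2 allyl bromide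
Product: 3 methyl 4-bromo-3-(prop-2-en-1-yloxy)benzoate
Conditions: K2CO3, DMF, rt
Reagents that add atoms: none
Why: Williamson etherification, in which the phenoxide formed by K2CO3 displaces bromide from allyl bromide by SN2 at oxygen while the methyl ester and the aryl bromide stay inert.

**Step 2**
Reactants: 3 methyl 4-bromo-3-(prop-2-en-1-yloxy)benzoate
Product: 4 [4-bromo-3-(prop-2-en-1-yloxy)phenyl]methanol
Conditions: iBu2AlH (2.5 equiv), CH2Cl2, −78 to 0 °C; aq. potassium sodium tartrate
Reagents that add atoms: none
Why: Hydride reduction of the ester with iBu2AlH should stop cleanly at the benzylic alcohol at low temperature without touching the aryl bromide or the allyl ether.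

**Step 3**
Reactants: 4 [4-bromo-3-(prop-2-en-1-yloxy)phenyl]methanol
Product: 5 {[4-bromo-3-(prop-2-en-1-yloxy)phenyl]methoxy}(tert-butyl)dimethylsilane
Conditions: TBSCl, imidazole, CH2Cl2, rt
Reagents that add atoms: tert-butyldimethylsilyl chloride, CC(C)(C)[Si](C)(C)Cl
Why: Imidazole-promoted silylation of a primary alcohol masks the acidic hydroxyl so that the organolithium step can be run with one equivalent of base.

**Step 4**
Reactants: 5 {[4-bromo-3-(prop-2-en-1-yloxy)phenyl]methoxy}(tert-butyl)dimethylsilane; 6 1,3-dichloroacetone
Product: 8 2-[4-({[tert-butyl(dimethyl)silyl]oxy}methyl)-2-(prop-2-en-1-yloxy)phenyl]-1,3-dichloropropan-2-ol, via aryllithium 7 (not isolated)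
Conditions: n-BuLi (1.05 equiv), THF, −78 °C, 15 min; then 6 in THF, −78 °C; AcOH quench at −78 °C
Reagents that add atoms: none
Why: Bromine–lithium exchange at −78 °C is faster than any attack on the allyl ether, the aryllithium then adds 1,2 to the doubly activated carbonyl of 1,3-dichloroacetone (the usual way 2-aryl-1,3-dichloropropan-2-ols are made from aryl organometallics), and the cold acidic quench protonates the alkoxide before it can expel chloride.

**Step 5**
Reactants: 8 2-[4-({[tert-butyl(dimethyl)silyl]oxy}methyl)-2-(prop-2-en-1-yloxy)phenyl]-1,3-dichloropropan-2-ol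
Product: 9 1,3-dichloro-2-[4-(hydroxymethyl)-2-(prop-2-en-1-yloxy)phenyl]propan-2-ol
Conditions: camphorsulfonic acid (cat.), MeOH, 0 °C to rt
Reagents that add atoms: none
Why: Acid-catalysed methanolysis removes the primary silyl ether, while the tertiary dichlorohydrin is left alone because two beta chlorines disfavour its benzylic cation and no base is present that could close an oxirane.

**Step 6**
Reactants: 9 1,3-dichloro-2-[4-(hydroxymethyl)-2-(prop-2-en-1-yloxy)phenyl]propan-2-ol; 10 (R)-2-methylbutanoic acid
Product: 11 [4-(1,3-dichloro-2-hydroxypropan-2-yl)-3-(prop-2-en-1-yloxy)phenyl]methyl (2R)-2-methylbutanoate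
Conditions: DCC, DMAP (cat.), CH2Cl2, 0 °C to rt
Reagents that add atoms: none
Why: Steglich esterification acylates the unhindered primary benzylic hydroxyl in preference to the tertiary one, and the mild carbodiimide activation should leave the alpha stereocentre of the (R)-acid intact.

**Step 7**
Reactants: 11 [4-(1,3-dichloro-2-hydroxypropan-2-yl)-3-(prop-2-en-1-yloxy)phenyl]methyl (2R)-2-methylbutanoate
Product: 12 {4-[(2R)-2-(chloromethyl)oxiran-2-yl]-3-(prop-2-en-1-yloxy)phenyl}methyl (2R)-2-methylbutanoate
Conditions: purified halohydrin dehalogenase of the HheC type (variant chosen by screening), Tris-SO4 buffer pH 7.5, DMSO (10% v/v), methyl tert-butyl ether overlay, 25 °C, pH-stat with aq. NaOH, short contact time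
Reagents that add atoms: none
Why: Proposed new method: in the active site the catalytic tyrosine removes the proton of the C8 hydroxyl while the halide pocket holds one CH2Cl group, and the alkoxide displaces that chloride by intramolecular SN2, which forms the O–C10 bond. The closest known reactions are the halohydrin-dehalogenase desymmetrisation of 1,3-dichloropropan-2-ol to epichlorohydrin and the enantioselective interconversion of tertiary halohydrins and 2,2-disubstituted oxiranes by the same enzyme class; a carbinol carbon bearing an ortho-substituted aryl group has not been shown, so variant screening or engineering is expected. The oxirane closes in the 3-exo-tet mode. The new stereocentre C8 is controlled by the chiral halide-binding pocket, which selects the pro-S chloromethyl arm and so should give the (R)-oxirane, while the remote (R)-2-methylbutanoate centre is a spectator. The step needs enantiotopic-group selectivity and chemoselectivity: the substrate offers two constitutionally identical arms on a hydroxyl acidified by two beta chlorines, pH 7.5 at 25 °C keeps the uncatalysed closure slow, a short contact time with continuous extraction into the ether phase limits chloride-mediated reopening, and purified enzyme free of esterase activity spares the C7 ester.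

**Step 8**
Reactants: 12 {4-[(2R)-2-(chloromethyl)oxiran-2-yl]-3-(prop-2-en-1-yloxy)phenyl}methyl (2R)-2-methylbutanoate
Product: 13 {4-[(2R)-1-(acetyloxy)-3-chloro-2-hydroxypropan-2-yl]-3-(prop-2-en-1-yloxy)phenyl}methyl (2R)-2-methylbutanoate
Conditions: CsOAc (1.5 equiv), AcOH (3 equiv), DMF, 50 °C
Reagents that add atoms: acetic acid, CC(=O)O; cesium acetate, CC(=O)[O-].[Cs+] (carrier of the nucleophilic acetate)
Why: Carboxylate opening of a 2,2-disubstituted oxirane, in which acetate attacks the unsubstituted ring carbon C10 by SN2 (the neopentyl-type CH2Cl carbon and the quaternary C8 are much slower), C8 is not touched so its configuration is kept, and the acetic acid buffer protonates the alkoxide at once so that the chlorohydrin neither recloses nor takes up a second acetate.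

**Step 9**
Reactants: 13 {4-[(2R)-1-(acetyloxy)-3-chloro-2-hydroxypropan-2-yl]-3-(prop-2-en-1-yloxy)phenyl}methyl (2R)-2-methylbutanoate
Product: 14 {4-[(2S)-2-[(acetyloxy)methyl]oxiran-2-yl]-3-(prop-2-en-1-yloxy)phenyl}methyl (2R)-2-methylbutanoate
Conditions: K2CO3 (powdered, 2 equiv), MeCN, rt
Reagents that add atoms: none
Why: Intramolecular Williamson reaction (3-exo-tet) of the tertiary alkoxide on the chloromethyl carbon C9, accelerated by the geminal substituents on C8, in an aprotic medium that spares the acetate and the C7 ester; no bond to C8 is broken, and the descriptor changes from R to S only because the substituent priorities change.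

**Step 10**
Reactants: 14 {4-[(2S)-2-[(acetyloxy)methyl]oxiran-2-yl]-3-(prop-2-en-1-yloxy)phenyl}methyl (2R)-2-methylbutanoate; 15 angelic acid ((2Z)-2-methylbut-2-enoic acid)
Product: 16 (2R)-3-(acetyloxy)-2-hydroxy-2-[4-({[(2R)-2-methylbutanoyl]oxy}methyl)-2-(prop-2-en-1-yloxy)phenyl]propyl (2Z)-2-methylbut-2-enoate
Conditions: Cs2CO3 (0.75 equiv), threefold excess of 15, DMF, 50 °C
Reagents that add atoms: none
Why: SN2 opening of the oxirane at C9 by cesium angelate with free angelic acid as proton donor, in which the acid is never activated as an electrophile so its Z geometry should be kept, and the buffered medium suppresses alkoxide-mediated acyl migration that would exchange the two arms.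

**Step 11**
Reactants: 16 (2R)-3-(acetyloxy)-2-hydroxy-2-[4-({[(2R)-2-methylbutanoyl]oxy}methyl)-2-(prop-2-en-1-yloxy)phenyl]propyl (2Z)-2-methylbut-2-enoate
Product: 17 (2R)-3-(acetyloxy)-2-hydroxy-2-[2-hydroxy-4-({[(2R)-2-methylbutanoyl]oxy}methyl)phenyl]propyl (2Z)-2-methylbut-2-enoate
Conditions: Pd(PPh3)4 (5 mol %), morpholine (3 equiv), THF, rt
Reagents that add atoms: none
Why: Tsuji–Trost-type deallylation, in which zerovalent palladium ionises the aryl allyl ether to a pi-allyl complex and the phenoxide, morpholine traps the allyl group, and the three esters, the tertiary alcohol and the Z olefin should be unaffected at room temperature.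

**Compound list**
1 | methyl 4-bromo-3-hydroxybenzoate | COC(=O)c1ccc(Br)c(O)c1 | starting material
2 | allyl bromide | C=CCBr | starting material
3 | methyl 4-bromo-3-(prop-2-en-1-yloxy)benzoate | COC(=O)c1ccc(Br)c(OCC=C)c1 | intermediate
4 | [4-bromo-3-(prop-2-en-1-yloxy)phenyl]methanol | OCc1ccc(Br)c(OCC=C)c1 | intermediate
5 | {[4-bromo-3-(prop-2-en-1-yloxy)phenyl]methoxy}(tert-butyl)dimethylsilane | CC(C)(C)[Si](C)(C)OCc1ccc(Br)c(OCC=C)c1 | intermediate
6 | 1,3-dichloroacetone | ClCC(=O)CCl | starting material
7 | [4-({[tert-butyl(dimethyl)silyl]oxy}methyl)-2-(prop-2-en-1-yloxy)phenyl]lithium | [Li]c1ccc(CO[Si](C)(C)C(C)(C)C)cc1OCC=C | intermediate (not isolated)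
8 | 2-[4-({[tert-butyl(dimethyl)silyl]oxy}methyl)-2-(prop-2-en-1-yloxy)phenyl]-1,3-dichloropropan-2-ol | ClCC(O)(CCl)c1ccc(CO[Si](C)(C)C(C)(C)C)cc1OCC=C | intermediate
9 | 1,3-dichloro-2-[4-(hydroxymethyl)-2-(prop-2-en-1-yloxy)phenyl]propan-2-ol | ClCC(O)(CCl)c1ccc(CO)cc1OCC=C | intermediate
10 | (R)-2-methylbutanoic acid | CC[C@@H](C)C(=O)O | starting material
11 | [4-(1,3-dichloro-2-hydroxypropan-2-yl)-3-(prop-2-en-1-yloxy)phenyl]methyl (2R)-2-methylbutanoate | ClCC(O)(CCl)c1ccc(COC(=O)[C@H](C)CC)cc1OCC=C | intermediate
12 | {4-[(2R)-2-(chloromethyl)oxiran-2-yl]-3-(prop-2-en-1-yloxy)phenyl}methyl (2R)-2-methylbutanoate | ClC[C@]1(CO1)c1ccc(COC(=O)[C@H](C)CC)cc1OCC=C | intermediate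
13 | {4-[(2R)-1-(acetyloxy)-3-chloro-2-hydroxypropan-2-yl]-3-(prop-2-en-1-yloxy)phenyl}methyl (2R)-2-methylbutanoate | ClC[C@](O)(COC(C)=O)c1ccc(COC(=O)[C@H](C)CC)cc1OCC=C | intermediate
14 | {4-[(2S)-2-[(acetyloxy)methyl]oxiran-2-yl]-3-(prop-2-en-1-yloxy)phenyl}methyl (2R)-2-methylbutanoate | CC(=O)OC[C@@]1(CO1)c1ccc(COC(=O)[C@H](C)CC)cc1OCC=C | intermediate
15 | angelic acid, (2Z)-2-methylbut-2-enoic acid | C/C=C(/C)C(=O)O | starting material
16 | (2R)-3-(acetyloxy)-2-hydroxy-2-[4-({[(2R)-2-methylbutanoyl]oxy}methyl)-2-(prop-2-en-1-yloxy)phenyl]propyl (2Z)-2-methylbut-2-enoate | C/C=C(/C)C(=O)OC[C@](O)(COC(C)=O)c1ccc(COC(=O)[C@H](C)CC)cc1OCC=C | intermediate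
17 | (2R)-3-(acetyloxy)-2-hydroxy-2-[2-hydroxy-4-({[(2R)-2-methylbutanoyl]oxy}methyl)phenyl]propyl (2Z)-2-methylbut-2-enoate | C/C=C(/C)C(=O)OC[C@](O)(COC(C)=O)c1ccc(COC(=O)[C@H](C)CC)cc1O | target

**Step count**
Total steps: 11. Longest linear sequence: 11 steps (1 to 17).

**Steps most likely to fail**

Step 7. Turnover of the bulky ortho-alkoxyaryl tertiary substrate may be slow enough that uncatalysed closure and chloride-mediated reopening compete, so that discrimination between the two chloromethyl arms is lost. The fallback uses known chemistry and sets out from 11. K2CO3 in MeCN closes the oxirane without selectivity and should give 12 together with its C8 epimer, {4-[(2S)-2-(chloromethyl)oxiran-2-yl]-3-(prop-2-en-1-yloxy)phenyl}methyl (2R)-2-methylbutanoate F1. The two epimers are separated by preparative chromatography on a chiral stationary phase. F1 is returned to prochiral 11 by chloride opening at the oxirane CH2 (LiCl, AcOH, THF) and recycled. The route is rejoined at 12.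

Step 8. Control of the acetate opening may be lost through attack at the benzylic carbon C8 or direct displacement at the chloromethyl carbon, either of which erodes the configuration, or through slow reclosure and a second opening that erases the difference between the arms. The fallback sets out from 11 and moves the desymmetrisation to the fully oxygenated stage. Excess CsOAc in DMF at 90 °C should carry both arms through oxirane closure and opening to the symmetric bis-acetate {4-[1,3-bis(acetyloxy)-2-hydroxypropan-2-yl]-3-(prop-2-en-1-yloxy)phenyl}methyl (2R)-2-methylbutanoate F2. A lipase (Candida antarctica lipase B or Burkholderia cepacia lipase, phosphate buffer pH 7, rt) is then used to hydrolyse the pro-R acetoxymethyl arm. This is hydrolase desymmetrisation of a prochiral 2-substituted propane-1,3-diol diacetate, an established reaction class, and should give {4-[(2S)-1-(acetyloxy)-2,3-dihydroxypropan-2-yl]-3-(prop-2-en-1-yloxy)phenyl}methyl (2R)-2-methylbutanoate F3. Immediate sulfonylation of the primary hydroxyl (MsCl, Et3N, CH2Cl2, −20 °C) stops 1,3-acetyl migration and gives {4-[(2R)-1-(acetyloxy)-2-hydroxy-3-[(methanesulfonyl)oxy]propan-2-yl]-3-(prop-2-en-1-yloxy)phenyl}methyl (2R)-2-methylbutanoate F4. K2CO3 in MeCN closes the oxirane, and the route is rejoined at 14.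

Step 4. Proton transfer from the acidic 1,3-dichloroacetone to the basic aryllithium (enolisation) may outrun carbonyl addition, or the lithium alkoxide may lose chloride before the quench. The fallback sets out from 5. After the same bromine–lithium exchange, aryllithium 7 is acylated with 2-chloro-N-methoxy-N-methylacetamide to give 2-chloro-1-[4-({[tert-butyl(dimethyl)silyl]oxy}methyl)-2-(prop-2-en-1-yloxy)phenyl]ethan-1-one F5. Chloromethyllithium, generated in the presence of F5 from ICH2Cl and MeLi·LiBr in THF at −78 °C, adds to the carbonyl, and an AcOH quench at −78 °C should give 8. The second chloromethyl arm is thus attached by one-carbon homologation and the enolisable dichloroketone is avoided. The route is rejoined at 8.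

**Further compounds**
F1 | step 7 | {4-[(2S)-2-(chloromethyl)oxiran-2-yl]-3-(prop-2-en-1-yloxy)phenyl}methyl (2R)-2-methylbutanoate | ClC[C@@]1(CO1)c1ccc(COC(=O)[C@H](C)CC)cc1OCC=C
F2 | step 8 | {4-[1,3-bis(acetyloxy)-2-hydroxypropan-2-yl]-3-(prop-2-en-1-yloxy)phenyl}methyl (2R)-2-methylbutanoate | CC(=O)OCC(O)(COC(C)=O)c1ccc(COC(=O)[C@H](C)CC)cc1OCC=C
F3 | step 8 | {4-[(2S)-1-(acetyloxy)-2,3-dihydroxypropan-2-yl]-3-(prop-2-en-1-yloxy)phenyl}methyl (2R)-2-methylbutanoate | OC[C@](O)(COC(C)=O)c1ccc(COC(=O)[C@H](C)CC)cc1OCC=C
F4 | step 8 | {4-[(2R)-1-(acetyloxy)-2-hydroxy-3-[(methanesulfonyl)oxy]propan-2-yl]-3-(prop-2-en-1-yloxy)phenyl}methyl (2R)-2-methylbutanoate | CS(=O)(=O)OC[C@](O)(COC(C)=O)c1ccc(COC(=O)[C@H](C)CC)cc1OCC=C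
F5 | step 4 | 2-chloro-1-[4-({[tert-butyl(dimethyl)silyl]oxy}methyl)-2-(prop-2-en-1-yloxy)phenyl]ethan-1-one | ClCC(=O)c1ccc(CO[Si](C)(C)C(C)(C)C)cc1OCC=C
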